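**Plan**

- Feature: in ring B (the phenol ring) the C2–Br carbon lies between the C1–OH carbon and C3–H, and C6, the other neighbour of C1, carries the ether oxygen to ring A. A Br–C unit beside a C–O carbon is what dibromocarbene insertion next to an enol ether delivers.
- Cuts: first the C4–Br bond of ring B (para to OH). Then the ring bonds C1–C2 and C2–C3 of ring B, so that C2 and its bromine leave as dibromocarbene and a five-membered 2-aryloxy-3-silyloxycyclopentadiene remains. Then the O–Si bond, the aryl ether bond to C6 (phenol plus epoxy ketone) and the ortho C–Br bond of ring A.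
- Forward: ring A is bought as 4-bromoguaiacol and brominated once. Cyclopentenone is epoxidised, opened by the phenol and dehydrated to the 2-aryloxy enone. Kinetic O-silylation gives the diene. Ring B then arises by one-carbon expansion of the five-membered ring and is brominated last.
- Stereochemistry: the target has no stereocentre. The stereocentres of 4, 5 and 10 are transient and racemic.

Key step: step 5

Remark: compounds 4, 5 and 10 are racemic; each SMILES shows one enantiomer of the stated relative configuration.

**Route**

Step 1
Reactants: 1 4-bromo-2-methoxyphenol (4-bromoguaiacol)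
Product: 2 2,4-dibromo-6-methoxyphenol
Conditions: NBS (1.05 equiv), iPr2NH (0.1 equiv), CH2Cl2, 0 °C → rt
Reagents that add atoms: N-bromosuccinimide O=C1CCC(=O)N1Br
Why: Amine-catalysed electrophilic bromination with NBS, in which the N-bromoamine is delivered through a hydrogen bond to the phenolic OH, should substitute the only free position ortho to the hydroxyl of 1, the para position already carrying bromine.

Step 2
Reactants: 3 cyclopent-2-en-1-one
Product: 4 6-oxabicyclo[3.1.0]hexan-2-one (2,3-epoxycyclopentanone; cis-fused; racemic)
Conditions: 30% aq. H2O2, NaOH (cat.), MeOH, 0 °C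
Reagents that add atoms: hydrogen peroxide OO
Why: Weitz–Scheffer epoxidation: hydroperoxide adds in conjugate fashion to the enone and the enolate closes onto the O–O bond, giving an oxirane that on a five-membered ring can only be cis-fused and is formed as the racemate.

Step 3
Reactants: 4 6-oxabicyclo[3.1.0]hexan-2-one; 2 2,4-dibromo-6-methoxyphenol
Product: 6 2-(2,4-dibromo-6-methoxyphenoxy)cyclopent-2-en-1-one, via hydroxy ketone 5 (not isolated)
Conditions: Cs2CO3 (0.3 equiv), DMF, rt → 50 °C
Reagents that add atoms: none
Why: The phenoxide of 2 should open the carbonyl-activated oxirane by SN2 attack at the α-carbon with inversion to trans-hydroxy ketone 5, whose acidified α-hydrogen allows E1cB loss of the β-hydroxyl under the same base (the known conversion of α,β-epoxy ketones and phenols into α-aryloxy enones), so both stereocentres disappear.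

Step 4
Reactants: 6 2-(2,4-dibromo-6-methoxyphenoxy)cyclopent-2-en-1-one
Product: 8 2-(2,4-dibromo-6-methoxyphenoxy)-3-(tert-butyldimethylsilyloxy)cyclopenta-1,3-diene, via lithium dienolate 7 (not isolated)
Conditions: LiN(SiMe3)2 (1.1 equiv), THF, −78 °C; then TBSOTf (1.15 equiv), −78 → −40 °C; cold pentane/aq. NaHCO3 work-up, used at once
Reagents that add atoms: tert-butyldimethylsilyl trifluoromethanesulfonate CC(C)(C)[Si](C)(C)OS(=O)(=O)C(F)(F)F
Why: Kinetic deprotonation at C5, the only α-CH2 of the enone, by the hindered amide (too weak a base to metalate ring A between its bromines) gives cross-conjugated dienolate 7, which the silyl triflate traps on oxygen; this is the usual preparation of 2-silyloxycyclopenta-1,3-dienes from cyclopentenones, and the tert-butyldimethylsilyl group is chosen so that the ether survives alkoxide in step 5.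

Step 5
Reactants: 8 2-(2,4-dibromo-6-methoxyphenoxy)-3-(tert-butyldimethylsilyloxy)cyclopenta-1,3-diene; 9 bromoform
Product: 12 2-bromo-6-(2,4-dibromo-6-methoxyphenoxy)phenol, via dibromocyclopropane 10 (not isolated), via aryl silyl ether 11 (not isolated)
Conditions: 9 (3 equiv), KOtBu (4 equiv, in portions), pentane, −30 → 0 °C; then KHF2, MeOH–THF, rt
Reagents that add atoms: none
Why: α-Elimination of KCBr3 gives dibromocarbene, which adds in a concerted (2+1) fashion to the silyloxy-substituted C3=C4 bond of 8 to give cis-fused cyclopropane 10; disrotatory electrocyclic opening of the ring-fusion bond with loss of one bromide, pushed by the silyloxy oxygen, gives a cyclohexadienyl cation that loses a proton from its CH2 group, so ring B appears as aryl silyl ether 11, which KHF2 then cleaves. The closest known reaction types are the dihalocarbene ring expansion of cyclic silyl enol ethers to 2-halo enones and of cyclopentadienes and indenes to halobenzenes and 2-halonaphthalenes (Ciamician–Dennstedt-type one-carbon insertion). Ring B is thus closed by enlargement of the five-membered ring, both new C–C bonds running from the carbene carbon (to the C–O carbon and to its CH neighbour), and not by cyclisation of a chain. No stereocentre remains, because the two bridgehead centres of racemic 10 are erased on opening. The carbene must choose the silyloxy alkene over the aryloxy alkene, which the stronger O–Si donor, the electron-poor dibromoarene on the other oxygen and the shielding by the ortho bromine and methoxyl of ring A should secure; the CH2 of the diene must also stay in place, for which the low temperature, the excess of the more acidic bromoform and the portionwise base are chosen. The silyl group stays on oxygen until the carbene is spent, so that no phenoxide meets dibromocarbene.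

Step 6
Reactants: 12 2-bromo-6-(2,4-dibromo-6-methoxyphenoxy)phenol
Product: 13 2,4-dibromo-6-(2,4-dibromo-6-methoxyphenoxy)phenol (CNP0236935.0)
Conditions: Br2 (1.0 equiv), AcOH, rt
Reagents that add atoms: bromine BrBr
Why: Electrophilic aromatic bromination should take the one activated position left, para to the free hydroxyl of ring B whose two ortho positions are occupied, while ring A, an aryl ether with two bromines, is far less nucleophilic.

**Compound list**

1 | 4-bromo-2-methoxyphenol | COc1cc(Br)ccc1O | starting material
2 | 2,4-dibromo-6-methoxyphenol | COc1cc(Br)cc(Br)c1O | intermediate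
3 | cyclopent-2-en-1-one | O=C1C=CCC1 | starting material
4 | 6-oxabicyclo[3.1.0]hexan-2-one (cis-fused, racemic) | O=C1CC[C@@H]2O[C@H]12 | intermediate
5 | trans-2-(2,4-dibromo-6-methoxyphenoxy)-3-hydroxycyclopentan-1-one (racemic) | O=C1CC[C@H](O)[C@H]1Oc1c(Br)cc(Br)cc1OC | intermediate
6 | 2-(2,4-dibromo-6-methoxyphenoxy)cyclopent-2-en-1-one | O=C1CCC=C1Oc1c(Br)cc(Br)cc1OC | intermediate
7 | lithium 5-(2,4-dibromo-6-methoxyphenoxy)cyclopenta-1,4-dien-1-olate | [Li]OC1=CCC=C1Oc1c(Br)cc(Br)cc1OC | intermediate
8 | 2-(2,4-dibromo-6-methoxyphenoxy)-3-(tert-butyldimethylsilyloxy)cyclopenta-1,3-diene | CC(C)(C)[Si](C)(C)OC1=CCC=C1Oc1c(Br)cc(Br)cc1OC | intermediate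
9 | bromoform | BrC(Br)Br | starting material
10 | 6,6-dibromo-1-(tert-butyldimethylsilyloxy)-2-(2,4-dibromo-6-methoxyphenoxy)bicyclo[3.1.0]hex-2-ene (cis-fused, racemic) | BrC1(Br)[C@@H]2CC=C(Oc3c(Br)cc(Br)cc3OC)[C@]12O[Si](C)(C)C(C)(C)C | intermediate
11 | tert-butyl[2-bromo-6-(2,4-dibromo-6-methoxyphenoxy)phenoxy]dimethylsilane | CC(C)(C)[Si](C)(C)Oc1c(Br)cccc1Oc1c(Br)cc(Br)cc1OC | intermediate
12 | 2-bromo-6-(2,4-dibromo-6-methoxyphenoxy)phenol | COc1cc(Br)cc(Br)c1Oc1cccc(Br)c1O | intermediate
13 | 2,4-dibromo-6-(2,4-dibromo-6-methoxyphenoxy)phenol | COc1cc(Br)cc(Br)c1Oc1cc(Br)cc(Br)c1O | target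

**Count**

Total steps: 6. Longest linear sequence: 5 steps (steps 1, 3, 4, 5, 6; the branch through step 2 is equally long).

**Steps most likely to fail**

Step 5. Alkoxide may shift the ring CH2 of the diene by deprotonation and reprotonation, or a 1,5-hydrogen shift may do so, before cyclopropanation; the carbene may also add to the aryloxy alkene. Either course would insert the CBr unit into the wrong ring bond. The fallback gives up the ring expansion, sets out from 2 and comes back at 12. Nucleophilic aromatic substitution of the fluoride of bought 2-bromo-6-fluorobenzaldehyde (O=Cc1c(F)cccc1Br) by the phenoxide of 2 (K2CO3, DMF, 90 °C) should give 2-bromo-6-(2,4-dibromo-6-methoxyphenoxy)benzaldehyde F1. Baeyer–Villiger oxidation of the aldehyde with mCPBA in CH2Cl2 should give 2-bromo-6-(2,4-dibromo-6-methoxyphenoxy)phenyl formate F2, and methanolysis (K2CO3, MeOH) should return phenol 12.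

Step 3. The hindered, weakly nucleophilic phenoxide may open the oxirane slowly while base isomerises or oligomerises the epoxy ketone. The fallback forms the ether bond on an α-halo ketone, sets out from 2 and comes back at 6. Alkylation of 2 with bought 2-chlorocyclopentan-1-one (O=C1CCCC1Cl; K2CO3, KI cat., acetone, reflux) should give 2-(2,4-dibromo-6-methoxyphenoxy)cyclopentan-1-one F3. Equilibrating silylation (Me3SiCl, NaI, Et3N, MeCN) should give the more substituted enol ether {[2-(2,4-dibromo-6-methoxyphenoxy)cyclopent-1-en-1-yl]oxy}trimethylsilane F4, and Saegusa–Ito dehydrogenation with Pd(OAc)2 in MeCN should give enone 6.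

Step 4. Deprotonation at the γ-CH2, equilibration of the dienolate or hydrogen shifts during work-up may give regioisomeric dienes. The fallback runs the same carbene expansion one oxidation level lower, where no cyclopentadiene is involved; it sets out from 6 and comes back at 12. Conjugate reduction of 6 with [(Ph3P)CuH]6 in benzene should give the saturated ketone 2-(2,4-dibromo-6-methoxyphenoxy)cyclopentan-1-one F3, the compound of the fallback for step 3 reached here from 6. Kinetic enolisation away from the aryloxy carbon (LiN(SiMe3)2, THF, −78 °C; TBSOTf) should give tert-butyl{[5-(2,4-dibromo-6-methoxyphenoxy)cyclopent-1-en-1-yl]oxy}dimethylsilane F5. Dibromocarbene (CHBr3, KOtBu, pentane, −30 → 0 °C) should expand it to 2-bromo-6-(2,4-dibromo-6-methoxyphenoxy)cyclohex-2-en-1-one F6, and dehydrogenation (I2 cat., DMSO, 90 °C) should aromatise this enone to 12.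

**Further compounds**

F1 | step 5 | 2-bromo-6-(2,4-dibromo-6-methoxyphenoxy)benzaldehyde | O=Cc1c(Br)cccc1Oc1c(Br)cc(Br)cc1OC
F2 | step 5 | 2-bromo-6-(2,4-dibromo-6-methoxyphenoxy)phenyl formate | O=COc1c(Br)cccc1Oc1c(Br)cc(Br)cc1OC
F3 | step 3 | 2-(2,4-dibromo-6-methoxyphenoxy)cyclopentan-1-one (racemic) | O=C1CCCC1Oc1c(Br)cc(Br)cc1OC
F4 | step 3 | {[2-(2,4-dibromo-6-methoxyphenoxy)cyclopent-1-en-1-yl]oxy}trimethylsilane | C[Si](C)(C)OC1=C(Oc2c(Br)cc(Br)cc2OC)CCC1
F5 | step 4 | tert-butyl{[5-(2,4-dibromo-6-methoxyphenoxy)cyclopent-1-en-1-yl]oxy}dimethylsilane (racemic) | CC(C)(C)[Si](C)(C)OC1=CCCC1Oc1c(Br)cc(Br)cc1OC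
F6 | step 4 | 2-bromo-6-(2,4-dibromo-6-methoxyphenoxy)cyclohex-2-en-1-one (racemic) | O=C1C(Br)=CCCC1Oc1c(Br)cc(Br)cc1OC
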